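**Assumption (one line):** the SMILES is read as the all‑trans, C2‑symmetric (2R,3S,4S,5R)‑2,5‑diaryl‑3,4‑bis(hydroxymethyl)tetrahydrofuran. The phenols are carried as benzyl ethers and the primary alcohols as TBS ethers until the end.

## Retrosynthetic overview
1. The target comes from global debenzylation of dibenzyl diol **10**, which comes from desilylation of THF **9**.
2. The only ring, the 2,5‑trans‑diaryl THF, is formed last, by acid‑mediated dehydrative cyclisation of the 1,4‑diaryl‑1,4‑diol **8**. The benzylic cation equilibrates to the all‑trans ring, and the C8/C8′ centres that carry the CH2OR groups are not touched.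
3. Diol **8** comes from the bidirectional Evans syn‑aldol adduct **5** by LiBH4 reduction and selective primary silylation.
4. Adduct **5** comes from the bis‑imide **3** (succinyl chloride plus (R)‑4‑benzyloxazolidinone) and two equivalents of O‑benzylvanillin **4**. This one step sets all four stereocentres.

## Route

**Step 1**
Reactants: **1** (R)‑4‑benzyl‑oxazolidin‑2‑one (2 equiv); **2** succinyl chloride (1 equiv)
Product: **3** 1,4‑bis[(4R)‑4‑benzyl‑2‑oxo‑oxazolidin‑3‑yl]butane‑1,4‑dione
Conditions: n‑BuLi, THF, –78 °C; then **2**, –78 °C → rt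
Reagents that add atoms: none beyond reactant **2**; n‑BuLi only deprotonates.
Why: N‑acylation of the lithium oxazolidinone anion (Schotten–Baumann‑type imide formation) gives the C2‑symmetric bis‑imide. The auxiliary stereocentres come from the starting material.

**Step 2**
Reactants: **3**; **4** 4‑(benzyloxy)‑3‑methoxybenzaldehyde (O‑benzylvanillin, 2.4 equiv)
Product: **5** bis‑aldol adduct, (2R,3R)‑2,3‑bis{(R)‑[4‑(benzyloxy)‑3‑methoxyphenyl](hydroxy)methyl}succinyl bis[(4R)‑4‑benzyloxazolidin‑2‑one]
Conditions: Bu2BOTf (2.4 equiv), i‑Pr2NEt (2.6 equiv), CH2Cl2, 0 °C; then **4**, –78 → 0 °C; then pH 7 buffer/MeOH/H2O2, 0 °C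
Reagents that add atoms: none; boron is removed in the oxidative work‑up.
Why: This is an Evans syn‑aldol. Each imide forms a Z‑boron enolate and reacts through a Zimmerman–Traxler transition state, with the aldehyde attacking the face opposite the benzyl group. The (R)‑auxiliary gives the (2R,3R)‑syn adduct on both halves, and because the reagent is C2‑symmetric the product is the C2‑symmetric (R,R)‑type succinate core. This sets C7, C8, C8′ and C7′.

**Step 3**
Reactants: **5**
Product: **6** (2S,3S)‑2,3‑bis{(R)‑[4‑(benzyloxy)‑3‑methoxyphenyl](hydroxy)methyl}butane‑1,4‑diol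
Conditions: LiBH4, THF, 0 °C → rt; then aq. NH4Cl
Reagents that add atoms: none (hydride only). Auxiliary **1** is recovered.
Why: LiBH4 cleaves the N‑acyl oxazolidinones reductively to primary alcohols, and no acidic α‑C–H remains afterwards, so C8 and C8′ cannot epimerise. Any γ‑lactone formed by transient lactonisation is also reduced to the same tetrol.

**Step 4**
Reactants: **6**; **7** TBSCl (2.2 equiv)
Product: **8** (2S,3S)‑1,4‑bis(TBSO)‑2,3‑bis{(R)‑aryl(hydroxy)methyl}butane
Conditions: **7**, imidazole, DMF, 0 °C → rt
Reagents that add atoms: TBSCl, CC(C)(C)[Si](C)(C)Cl (compound **7**)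
Why: Silylation is chemoselective for the unhindered primary alcohols over the branched benzylic secondary alcohols. It masks the nucleophilic C9/C9′ oxygens so they cannot compete in the next step, which would give 7,9′‑epoxy (lariciresinol‑type) products.

**Step 5**
Reactants: **8**
Product: **9** (2R,3S,4S,5R)‑2,5‑bis[4‑(benzyloxy)‑3‑methoxyphenyl]‑3,4‑bis(TBSO‑methyl)tetrahydrofuran
Conditions: CSA (10 mol%), CH2Cl2, 4 Å MS, 0 °C → rt
Reagents that add atoms: none (net loss of H2O).
Why: This is acid‑catalysed dehydrative cyclisation (SN1 / 5‑exo etherification). The p‑alkoxyaryl benzylic cation is captured by the other benzylic hydroxyl, and the reversible ionisation funnels material to the thermodynamically favoured all‑trans THF, with each aryl trans to its neighbouring CH2OTBS. The syn‑aldol C7/C7′ configuration already matches this outcome. C8 and C8′ are not involved and keep their configuration. A furofuran cannot form because the 3,4‑substituents are trans.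

**Step 6**
Reactants: **9**
Product: **10** (2R,3S,4S,5R)‑2,5‑bis[4‑(benzyloxy)‑3‑methoxyphenyl]‑3,4‑bis(hydroxymethyl)tetrahydrofuran
Conditions: TBAF, THF, 0 °C → rt
Reagents that add atoms: none (silyl groups are removed).
Why: Fluoride removes the primary TBS ethers (Si–F driven desilylation). The benzyl ethers, aryl methyl ethers and THF ring are untouched, and no stereocentre is affected.

**Step 7**
Reactants: **10**
Product: **11** (+)‑neoolivil
Conditions: H2 (1 atm), 10% Pd/C, EtOAc/EtOH, rt, short reaction time
Reagents that add atoms: none (hydrogen only; toluene is the by‑product).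
Why: Catalytic hydrogenolysis cleaves the aryl benzyl ethers to the free phenols (standard deprotection at the end of lignan syntheses). No stereocentre is involved, and the mild conditions spare the benzylic ring C–O bonds.

## Compound list
1 | (R)‑4‑benzyl‑oxazolidin‑2‑one | O=C1N[C@H](Cc2ccccc2)CO1 | starting material
2 | succinyl chloride | ClC(=O)CCC(=O)Cl | starting material
3 | 1,4‑bis[(4R)‑4‑benzyl‑2‑oxo‑oxazolidin‑3‑yl]butane‑1,4‑dione | O=C(CCC(=O)N1[C@H](Cc2ccccc2)COC1=O)N1[C@H](Cc2ccccc2)COC1=O | intermediate
4 | 4‑(benzyloxy)‑3‑methoxybenzaldehyde | COc1cc(C=O)ccc1OCc1ccccc1 | starting material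
5 | bis‑aldol adduct (all R) | O=C(N1[C@H](Cc2ccccc2)COC1=O)[C@@H]([C@@H](O)c1ccc(OCc2ccccc2)c(OC)c1)[C@H]([C@@H](O)c1ccc(OCc2ccccc2)c(OC)c1)C(=O)N1[C@H](Cc2ccccc2)COC1=O | intermediate
6 | (2S,3S)‑2,3‑bis{(R)‑aryl(hydroxy)methyl}butane‑1,4‑diol (aryl = 4‑OBn‑3‑OMe‑phenyl) | OC[C@@H]([C@@H](O)c1ccc(OCc2ccccc2)c(OC)c1)[C@H]([C@@H](O)c1ccc(OCc2ccccc2)c(OC)c1)CO | intermediate
7 | tert‑butyldimethylsilyl chloride | CC(C)(C)[Si](C)(C)Cl | starting material
8 | bis‑TBS ether of **6** (primary OH silylated) | CC(C)(C)[Si](C)(C)OC[C@@H]([C@@H](O)c1ccc(OCc2ccccc2)c(OC)c1)[C@H]([C@@H](O)c1ccc(OCc2ccccc2)c(OC)c1)CO[Si](C)(C)C(C)(C)C | intermediate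
9 | all‑trans 2,5‑diaryl‑3,4‑bis(TBSOCH2)THF | COc1cc([C@@H]2O[C@@H](c3ccc(OCc4ccccc4)c(OC)c3)[C@H](CO[Si](C)(C)C(C)(C)C)[C@H]2CO[Si](C)(C)C(C)(C)C)ccc1OCc1ccccc1 | intermediate
10 | all‑trans 2,5‑bis(4‑OBn‑3‑OMe‑phenyl)‑3,4‑bis(hydroxymethyl)THF | COc1cc([C@@H]2O[C@@H](c3ccc(OCc4ccccc4)c(OC)c3)[C@H](CO)[C@H]2CO)ccc1OCc1ccccc1 | intermediate
11 | (+)‑neoolivil | COc1cc([C@@H]2O[C@@H](c3ccc(O)c(OC)c3)[C@H](CO)[C@H]2CO)ccc1O | target

**Total steps:** 7. **Longest linear sequence:** 7 (1/2 → 3 → 5 → 6 → 8 → 9 → 10 → 11).

## Three steps most likely to fail, with fallbacks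
1. **Step 2 (bidirectional Evans aldol).** The bis‑enolate may behave as a conjugated dienediolate, and the second aldol is hindered or only partly matched, giving meso or mono‑aldol products.
   Fallback: change the way C8–C8′ is built. Dimerise methyl 4‑benzyloxy‑3‑methoxybenzoylacetate oxidatively (I2, base) to the dimethyl 2,3‑diaroylsuccinate. Then do a Ru‑catalysed asymmetric transfer hydrogenation with dynamic kinetic resolution to the diol diester, and reduce with LiAlH4 to tetrol **6**. Because C7 is re‑equilibrated in step 5, only the C8/C8′ configuration matters.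
2. **Step 5 (cyclisation).** The cation may eliminate to a styrene, undergo Friedel–Crafts closure to an aryltetralin, or be captured by a silyl ether oxygen to give 7,9′‑epoxy products.
   Fallback: oxidise diol **8** to the 1,4‑diketone under neutral conditions (DMP or MnO2). Then do a reductive etherification (Et3SiH, TMSOTf, CH2Cl2, –78 °C) to form the trans THF through an oxocarbenium ion. This avoids the free benzylic cation.
3. **Step 7 (hydrogenolysis).** The benzylic THF C–O bonds could be cleaved, giving lariciresinol‑type ring‑opened by‑products.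
   Fallback: change the phenol protection. Use 4‑O‑TBS‑vanillin in place of **4** from step 2, so a single TBAF treatment removes the phenolic and primary silyl groups together. This eliminates hydrogenation altogether, provided the aryl silyl ethers survive steps 3 and 5.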